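The noon run slows down, and two of us quarrel over what that slowness means.

the same everywhere: substrate 0.50 M; initiator 2.7 mM
- spring: reagent 0.042 M; temperature 5 °C; run made earlier
- noon: reagent 0.74 M; temperature 20 °C; run made earlier
- red: reagent 0.120 M; temperature 20 °C; time 20 h
- amber: reagent 0.500 M; temperature 20 °C; time 20 h
- violet: reagent 0.350 M; temperature 20 °C; time 20 h
- ochre: reagent 1.00 M; temperature 20 °C; time 20 h
- green: reagent 0.0800 M; temperature 20 °C; time 20 h
- grey: reagent 0.250 M; temperature 20 °C; time 20 h

| run | time / h | target / % | substrate / % |
|---|---|---|---|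
| spring | 3.00 | 0 | 100 |
| spring | 8.00 | 1 | 101 |
| spring | 12.0 | 2 | 99 |
| spring | 20.0 | 2 | 97 |
| spring | 30.0 | 0 | 98 |
| noon | 1.33 | 5 | 99 |
| noon | 4.00 | 14 | 85 |
| noon | 6.00 | 17 | 82 |
| noon | 10.0 | 21 | 79 |
| noon | 15.0 | 26 | 75 |

(standard deviation of a reading: 2 percentage points)

- all flasks from highest to lowest amount of target, in percent of the substrate charged, at 20 h (red / amber / violet / ochre / green / grey)
- the amount of target, in percent of the substrate charged of the flask you put first, at 20 h
- the amount of target, in percent of the substrate charged of the flask you put last, at 20 h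

The noon run gains 14% in its first 4.00 h, then 5 percentage points in the 5.00 h after 10.0 h. Read from these scattered points, its rate has fallen by a factor of 3.50. Substrate still reads 75%, so its loss is too small to account for that. The spring run is cold and poor in reagent at once, so I leave it aside.

The forecaster scales noon's dose with “a rate proportional to reagent × substrate”. Target then follows the charge of reagent. She orders the flasks ochre > amber > violet > grey > red > green, and she gets 36% for ochre and 3.5% for green, a spread of 10.3. Her top is what a first-order curve to completion through the last noon reading gives.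

I hold another view, as a guess. The reagent destroys itself in pairs, a second-order loss. Its half-life then shortens as its charge grows, and the rate falls as 1/(1 + t/τ). The midpoints of those two noon stretches give τ = 2.20 h, a rough reading given the scatter. I carry one quantity, the reagent clock: this half-life times the charge, 97.7 M·min. The time divided by the clock and multiplied by c(reagent) counts the time in first half-lives, n.

Target grows as ln(1 + n). The last noon reading sets the scale at 12.6% per unit. Ochre has n = 12.3, so I reckon 32.7%. Green has n = 0.983, so I reckon 8.65%. My spread is 3.78, on a ratio of charges of 12.5.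

We agree on the order. I grant her one region: on my view, with n well below 1, ln(1 + n) lies near n, and her proportion holds. Green, the smallest charge, stands at the edge of it.

The flasks give ochre > amber > violet > grey > red > green, with ochre at 29.4% and green at 6.91%, a spread of 4.25.

    initiator → 2 initiating radical (k = 0.0124 h⁻¹, Ea = 97.0 kJ mol⁻¹)
    substrate + initiating radical → capped initiator + first chain carrier (k = 19400 L mol⁻¹ s⁻¹, Ea = 33.0 kJ mol⁻¹)
    reagent + first chain carrier ⇌ target + second chain carrier (K = 1.30, k = 2.93 × 10⁶ L mol⁻¹ h⁻¹, Ea = 41.0 kJ mol⁻¹, ΔH = −57.0 kJ mol⁻¹)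
    substrate + second chain carrier → released group + first chain carrier (k = 2.78 × 10⁶ L mol⁻¹ h⁻¹, Ea = 39.0 kJ mol⁻¹)
    2 first chain carrier → ended chains A (k = 5.00 × 10⁷ L mol⁻¹ s⁻¹, Ea = 8.00 kJ mol⁻¹)
    2 second chain carrier → ended chains B (k = 1.90 × 10⁷ L mol⁻¹ s⁻¹, Ea = 13.0 kJ mol⁻¹)
    2 reagent → homo dimer (k = 0.188 L mol⁻¹ h⁻¹, Ea = 72.0 kJ mol⁻¹)
    (constants at 20 °C)

The forecast's top stands 6.6 points too high. In ochre, 8.40% of the reagent is left at 20.0 h, and the clock's n gives 7.52%. For a neighbour of ochre with 0.40 M of reagent, the clock gives n = 4.91 and a reckoned target of 22.4%. That flask holds 20.7% of target.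

(The readings come from a simulation on assumed constants, noise included.)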